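## Retrosynthetic overview
1. The target is (2S,3S,5S), that is 2,3-syn and 3,5-syn. It comes from global hydrogenolysis of a tri-O-benzyl precursor (both phenols and the C2-OH).
2. The C5 carbinol comes from a hydroxyl-directed 1,3-syn reduction of a C3-hydroxy-C5-ketone.
3. The key C3–C4 bond comes from a chelation-controlled Mukaiyama aldol. It joins the silyl enol ether of O-benzylzingerone (C4–C7) to an (S)-α-benzyloxy aldehyde (C1–C3).
4. The aldehyde comes from O-benzyl-L-tyrosine: C2 is taken from the chiral pool by retentive diazotisation, followed by O-benzylation, reduction and oxidation.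
5. No ring is formed at any stage; both benzene rings are bought intact.

Assumption: O-benzyl-L-tyrosine (H-Tyr(Bzl)-OH) and zingerone (vanillylacetone) are taken as cheap commercial chemicals. The chain is numbered C1 (CH2 on the 4-hydroxyphenyl ring) to C7 (CH2 on the guaiacyl ring).

## Route

Step 1
Reactants: 1 O-benzyl-L-tyrosine
Product: 4 (S)-3-[4-(benzyloxy)phenyl]-2-hydroxypropanoic acid, via diazonium carboxylate 2 (not isolated), via alpha-lactone 3 (not isolated)
Conditions: NaNO2 (2.5 equiv), 1 M aq H2SO4/1,4-dioxane, 0 °C → rt, 16 h; recrystallise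
Reagents that add atoms: water, O
Why: In this diazotisation of an α-amino acid the carboxylate expels N2 (first inversion, giving 3) and water opens the α-lactone at Cα (second inversion), so the L-(S) centre is kept with net retention and becomes C2 (S).

Step 2
Reactants: 4 (S)-3-[4-(benzyloxy)phenyl]-2-hydroxypropanoic acid
Product: 5 methyl (S)-3-[4-(benzyloxy)phenyl]-2-hydroxypropanoate
Conditions: MeOH, H2SO4 (cat.), reflux, 4 h
Reagents that add atoms: methanol, CO
Why: Fischer esterification leaves the stereocentre untouched, and the aryl benzyl ether is stable to catalytic acid in methanol.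

Step 3
Reactants: 5 methyl (S)-3-[4-(benzyloxy)phenyl]-2-hydroxypropanoate
Product: 6 methyl (S)-2-(benzyloxy)-3-[4-(benzyloxy)phenyl]propanoate
Conditions: BnOC(=NH)CCl3 (1.5 equiv), TfOH (5 mol %), cyclohexane/CH2Cl2 2:1, 0 °C → rt
Reagents that add atoms: benzyl 2,2,2-trichloroacetimidate, N=C(OCc1ccccc1)C(Cl)(Cl)Cl
Why: Acid-catalysed trichloroacetimidate O-benzylation needs no base, so the enolisable α-centre of the hydroxy ester is not racemised, and it installs the chelating OBn group needed in step 8.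

Step 4
Reactants: 6 methyl (S)-2-(benzyloxy)-3-[4-(benzyloxy)phenyl]propanoate
Product: 7 (S)-2-(benzyloxy)-3-[4-(benzyloxy)phenyl]propan-1-ol
Conditions: LiAlH4 (1.0 equiv), THF, 0 °C, 1 h; H2O/aq NaOH work-up
Reagents that add atoms: none
Why: LiAlH4 reduction of the ester is fast at 0 °C, leaves benzyl ethers alone and does not involve the stereocentre.

Step 5
Reactants: 7 (S)-2-(benzyloxy)-3-[4-(benzyloxy)phenyl]propan-1-ol
Product: 8 (S)-2-(benzyloxy)-3-[4-(benzyloxy)phenyl]propanal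
Conditions: Dess–Martin periodinane (1.2 equiv), CH2Cl2, 0 °C → rt, 1 h; aq Na2S2O3/NaHCO3 wash; used the same day without chromatography
Reagents that add atoms: none
Why: Dess–Martin oxidation is non-basic and stops at the aldehyde, so the configurationally labile α-alkoxy aldehyde is obtained without epimerisation.

Step 6
Reactants: 9 zingerone, 4-(4-hydroxy-3-methoxyphenyl)butan-2-one
Product: 10 4-[4-(benzyloxy)-3-methoxyphenyl]butan-2-one
Conditions: BnBr (1.1 equiv), K2CO3 (1.5 equiv), DMF, rt, 12 h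
Reagents that add atoms: benzyl bromide, BrCc1ccccc1
Why: In this Williamson ether synthesis carbonate deprotonates only the phenol, so the ketone is not alkylated.

Step 7
Reactants: 10 4-[4-(benzyloxy)-3-methoxyphenyl]butan-2-one
Product: 12 ({4-[4-(benzyloxy)-3-methoxyphenyl]but-1-en-2-yl}oxy)trimethylsilane, via lithium enolate 11 (not isolated)
Conditions: LDA (1.1 equiv, from i-Pr2NH/n-BuLi), THF, −78 °C, slow addition of 10; TMSCl (1.3 equiv), −78 → 0 °C; pentane, cold aq NaHCO3; used crude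
Reagents that add atoms: chlorotrimethylsilane, C[Si](C)(C)Cl
Why: Kinetic deprotonation with LDA takes place at the unhindered methyl group, and O-silylation freezes the terminal enolate as the regiodefined silyl enol ether.

Step 8
Reactants: 8 (S)-2-(benzyloxy)-3-[4-(benzyloxy)phenyl]propanal; 12 ({4-[4-(benzyloxy)-3-methoxyphenyl]but-1-en-2-yl}oxy)trimethylsilane
Product: 15 (5S,6S)-6-(benzyloxy)-7-[4-(benzyloxy)phenyl]-1-[4-(benzyloxy)-3-methoxyphenyl]-5-hydroxyheptan-3-one, via titanium chelate 13 (not isolated), via titanium aldolate 14 (not isolated)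
Conditions: 8, TiCl4 (1.05 equiv), CH2Cl2, −78 °C, 10 min; then 12 (1.4 equiv), −78 °C, 1 h; H2O quench at −78 °C, aq NaHCO3 wash; chromatography
Reagents that add atoms: none
Why: In this chelation-controlled (Cram-chelate) Mukaiyama aldol TiCl4 locks C=O and C2-OBn in a five-membered chelate, and the enol silane attacks from the face bearing H rather than CH2Ar, which gives the 2,3-syn product with the new carbinol (target C3) as (S), typically ≥10:1.

Step 9
Reactants: 15 (5S,6S)-6-(benzyloxy)-7-[4-(benzyloxy)phenyl]-1-[4-(benzyloxy)-3-methoxyphenyl]-5-hydroxyheptan-3-one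
Product: 17 (2S,3S,5S)-2-(benzyloxy)-1-[4-(benzyloxy)phenyl]-7-[4-(benzyloxy)-3-methoxyphenyl]heptane-3,5-diol, via boron chelate 16 (not isolated)
Conditions: Et2BOMe (1.2 equiv), THF/MeOH 4:1, −78 °C, 30 min; NaBH4 (1.2 equiv), −78 °C, 4 h; aq work-up, then evaporation from MeOH (×5)
Reagents that add atoms: none
Why: In the Narasaka–Prasad reduction boron ties the C3-O and the C5 ketone into a six-membered chelate that external hydride attacks axially, which places the new C5-OH syn to C3-OH, that is (5S), usually with dr >20:1.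

Step 10
Reactants: 17 (2S,3S,5S)-2-(benzyloxy)-1-[4-(benzyloxy)phenyl]-7-[4-(benzyloxy)-3-methoxyphenyl]heptane-3,5-diol
Product: 18 (2S,3S,5S)-7-(4-hydroxy-3-methoxyphenyl)-1-(4-hydroxyphenyl)heptane-2,3,5-triol
Conditions: H2 (1 atm), 10 % Pd/C, MeOH/EtOAc 1:1, rt, 12 h
Reagents that add atoms: none
Why: Catalytic hydrogenolysis removes the two aryl benzyl ethers and the alkyl benzyl ether, and because none of the three carbinol carbons is benzylic, no C–O bond of the triol and no stereocentre is touched.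

## Compound list
1 | O-benzyl-L-tyrosine | OC(=O)[C@@H](N)Cc1ccc(OCc2ccccc2)cc1 | starting material
2 | (S)-α-diazonium carboxylate of 1 (zwitterion) | [O-]C(=O)[C@@H]([N+]#N)Cc1ccc(OCc2ccccc2)cc1 | intermediate
3 | (R)-3-[4-(benzyloxy)benzyl]oxiran-2-one (α-lactone) | O=C1[C@H](O1)Cc1ccc(OCc2ccccc2)cc1 | intermediate
4 | (S)-3-[4-(benzyloxy)phenyl]-2-hydroxypropanoic acid | OC(=O)[C@@H](O)Cc1ccc(OCc2ccccc2)cc1 | intermediate
5 | methyl (S)-3-[4-(benzyloxy)phenyl]-2-hydroxypropanoate | COC(=O)[C@@H](O)Cc1ccc(OCc2ccccc2)cc1 | intermediate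
6 | methyl (S)-2-(benzyloxy)-3-[4-(benzyloxy)phenyl]propanoate | COC(=O)[C@@H](OCc1ccccc1)Cc1ccc(OCc2ccccc2)cc1 | intermediate
7 | (S)-2-(benzyloxy)-3-[4-(benzyloxy)phenyl]propan-1-ol | OC[C@@H](OCc1ccccc1)Cc1ccc(OCc2ccccc2)cc1 | intermediate
8 | (S)-2-(benzyloxy)-3-[4-(benzyloxy)phenyl]propanal | O=C[C@@H](OCc1ccccc1)Cc1ccc(OCc2ccccc2)cc1 | intermediate
9 | zingerone, 4-(4-hydroxy-3-methoxyphenyl)butan-2-one | CC(=O)CCc1ccc(O)c(OC)c1 | starting material
10 | 4-[4-(benzyloxy)-3-methoxyphenyl]butan-2-one | CC(=O)CCc1ccc(OCc2ccccc2)c(OC)c1 | intermediate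
11 | lithium 4-[4-(benzyloxy)-3-methoxyphenyl]but-1-en-2-olate | [Li]OC(=C)CCc1ccc(OCc2ccccc2)c(OC)c1 | intermediate
12 | ({4-[4-(benzyloxy)-3-methoxyphenyl]but-1-en-2-yl}oxy)trimethylsilane | C=C(CCc1ccc(OCc2ccccc2)c(OC)c1)O[Si](C)(C)C | intermediate
13 | TiCl4 five-ring chelate of aldehyde 8 | [O+]1=C[C@@H]([O+](Cc2ccccc2)[Ti-2]1(Cl)(Cl)(Cl)Cl)Cc1ccc(OCc2ccccc2)cc1 | intermediate
14 | trichlorotitanium(IV) aldolate of 15 | COc1cc(CCC(=O)C[C@H](O[Ti](Cl)(Cl)Cl)[C@@H](OCc2ccccc2)Cc2ccc(OCc3ccccc3)cc2)ccc1OCc1ccccc1 | intermediate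
15 | (5S,6S)-6-(benzyloxy)-7-[4-(benzyloxy)phenyl]-1-[4-(benzyloxy)-3-methoxyphenyl]-5-hydroxyheptan-3-one | COc1cc(CCC(=O)C[C@H](O)[C@@H](OCc2ccccc2)Cc2ccc(OCc3ccccc3)cc2)ccc1OCc1ccccc1 | intermediate
16 | O-diethylboryl derivative (boron chelate) of 15 | COc1cc(CCC(=O)C[C@H](OB(CC)CC)[C@@H](OCc2ccccc2)Cc2ccc(OCc3ccccc3)cc2)ccc1OCc1ccccc1 | intermediate
17 | (2S,3S,5S)-2-(benzyloxy)-1-[4-(benzyloxy)phenyl]-7-[4-(benzyloxy)-3-methoxyphenyl]heptane-3,5-diol | COc1cc(CC[C@H](O)C[C@H](O)[C@@H](OCc2ccccc2)Cc2ccc(OCc3ccccc3)cc2)ccc1OCc1ccccc1 | intermediate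
18 | (2S,3S,5S)-7-(4-hydroxy-3-methoxyphenyl)-1-(4-hydroxyphenyl)heptane-2,3,5-triol | COc1cc(CC[C@H](O)C[C@H](O)[C@@H](O)Cc2ccc(O)cc2)ccc1O | target

## Step count and risks
Total steps: 10. Longest linear sequence: 8 (steps 1–5, then 8–10).

**Step 8 (most critical).** The risks are protodesilylation of 12, eroded diastereoselectivity and Lewis-acid damage.
- The fallback replaces the enol silane by a carbonyl allylation followed by oxidative cleavage. It sets out from lithium enolate 11 (made from 10 as in step 7) and aldehyde 8, and comes back to the route at 15.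
- Enolate 11 is trapped with PhNTf2 (THF, −78 °C → rt) to give 4-[4-(benzyloxy)-3-methoxyphenyl]but-1-en-2-yl trifluoromethanesulfonate F1.
- Kumada coupling of F1 with Me3SiCH2MgCl (Pd(PPh3)4 cat., THF, rt) gives {4-[4-(benzyloxy)-3-methoxyphenyl]-2-methylidenebutyl}trimethylsilane F2, a robust nucleophile that can be chromatographed.
- Hosomi–Sakurai allylation of SnCl4-chelated 8 with F2 (CH2Cl2, −78 °C) gives (2S,3S)-2-(benzyloxy)-1-[4-(benzyloxy)phenyl]-7-[4-(benzyloxy)-3-methoxyphenyl]-5-methylideneheptan-3-ol F3.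
- Lemieux–Johnson cleavage of the 1,1-disubstituted alkene (OsO4 cat., NaIO4, 2,6-lutidine, dioxane/H2O) unmasks ketone 15.

**Step 5.** The risk is epimerisation or decomposition of the α-alkoxy aldehyde during oxidation and isolation.
- The fallback reaches the aldehyde by reduction instead of oxidation. It sets out from ester 6, bypasses 7 and comes back at 8.
- MeNH(OMe)·HCl/i-PrMgCl (THF, −20 °C) converts 6 into (S)-2-(benzyloxy)-3-[4-(benzyloxy)phenyl]-N-methoxy-N-methylpropanamide F4.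
- LiAlH4 (THF, −78 °C) takes F4 to a stable chelated tetrahedral intermediate. This releases 8 only on a cold aq KHSO4 quench, immediately before step 8.

**Step 3.** The risks are sluggish benzylation or Friedel–Crafts side reactions with the imidate, and racemisation if base were used instead.
- The fallback removes the acidic α-hydrogen before benzylating. It sets out from hydroxy ester 5, bypasses 6 and comes back at 7.
- LiAlH4 reduces 5 to (S)-3-[4-(benzyloxy)phenyl]propane-1,2-diol F5.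
- TrCl/pyridine protects only the primary hydroxyl and gives (S)-1-[4-(benzyloxy)phenyl]-3-(trityloxy)propan-2-ol F6.
- NaH/BnBr/TBAI (THF) gives (S)-1-(benzyloxy)-4-[2-(benzyloxy)-3-(trityloxy)propyl]benzene F7. Strong base is harmless at this stage.
- TsOH·H2O (cat.) in MeOH/CH2Cl2 removes the trityl group to give 7.

## Further compounds
F1 | step 8 | 4-[4-(benzyloxy)-3-methoxyphenyl]but-1-en-2-yl trifluoromethanesulfonate | C=C(CCc1ccc(OCc2ccccc2)c(OC)c1)OS(=O)(=O)C(F)(F)F
F2 | step 8 | {4-[4-(benzyloxy)-3-methoxyphenyl]-2-methylidenebutyl}trimethylsilane | C=C(CCc1ccc(OCc2ccccc2)c(OC)c1)C[Si](C)(C)C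
F3 | step 8 | (2S,3S)-2-(benzyloxy)-1-[4-(benzyloxy)phenyl]-7-[4-(benzyloxy)-3-methoxyphenyl]-5-methylideneheptan-3-ol | COc1cc(CCC(=C)C[C@H](O)[C@@H](OCc2ccccc2)Cc2ccc(OCc3ccccc3)cc2)ccc1OCc1ccccc1
F4 | step 5 | (S)-2-(benzyloxy)-3-[4-(benzyloxy)phenyl]-N-methoxy-N-methylpropanamide | CON(C)C(=O)[C@@H](OCc1ccccc1)Cc1ccc(OCc2ccccc2)cc1
F5 | step 3 | (S)-3-[4-(benzyloxy)phenyl]propane-1,2-diol | OC[C@@H](O)Cc1ccc(OCc2ccccc2)cc1
F6 | step 3 | (S)-1-[4-(benzyloxy)phenyl]-3-(trityloxy)propan-2-ol | C(c1ccccc1)(c1ccccc1)(c1ccccc1)OC[C@@H](O)Cc1ccc(OCc2ccccc2)cc1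
F7 | step 3 | (S)-1-(benzyloxy)-4-[2-(benzyloxy)-3-(trityloxy)propyl]benzene | C(c1ccccc1)(c1ccccc1)(c1ccccc1)OC[C@@H](OCc1ccccc1)Cc1ccc(OCc2ccccc2)cc1
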